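**Plan**

- Cuts: the macrocycle at C12–C13 and at C4–C5 (two B-alkyl Suzuki–Miyaura couplings), C13 as a Wittig methylene on C14, the C1=C15 alkene as a dehydration, and the dihydrofuran at O–C2 and C1–C15, back to dihydroxyacetone and (E)-hex-2-en-4-ynal.
- Enabling feature: in the dihydrofuran ring (O, C2, C1, C15, C16) the unit C16–C15–C17 with its two oxygens is dihydroxyacetone and C2–C1–C14 is an enal, so one amine-catalysed oxa-Michael/aldol event makes both ring bonds.
- Forward order: furan ring first (held as a lactol-bridged bicycle), the C5–C12 chain joined at C4, epoxide, C14 vinyl group, ring alkene, 14-membered ring last.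
- Stereochemistry: C2 from the (S)-prolinol silyl ether catalyst in the key step; the (7R,8R)-epoxide from Shi epoxidation (reagent control); the three (E)-alkenes from syn-hydrozirconation/iodination or syn-carboalumination followed by stereoretentive cross-coupling.

Key step: step 2

Remark: cembrane numbering is used (C1=C15 ring alkene, C2 the oxygenated CH, C16 the ring CH2, C17 the acetoxymethyl carbon, C18–C20 the methyls on C4, C8, C12). C1, C15 and the lactol carbon of 6–10 and 17–23 are transient centres, drawn as the cis-fused, 1,2-trans isomer with the lactol carbon undefined. The facial sense assigned to the (S)-catalyst follows the usual shielding model and is to be checked on 7; the (R)-catalyst is used if it proves opposite.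

**Step 1**
Reactants: 1 but-2-yn-1-ol; 2 (triphenyl-λ5-phosphanylidene)acetaldehyde
Product: 4 (2E)-hex-2-en-4-ynal, via but-2-ynal 3 (not isolated)
Conditions: MnO2 (activated, excess), CH2Cl2, rt; filter; then 2, CH2Cl2, 0 °C to rt
Reagents that add atoms: none
Why: MnO2 oxidises the propargylic alcohol to the ynal and the stabilised ylide converts it to the (E)-enal (Wittig reaction); the enal formed is less electrophilic than the ynal, so a single homologation is expected.

**Step 2**
Reactants: 4 (2E)-hex-2-en-4-ynal; 5 1,3-dihydroxyacetone (charged as its dimer)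
Product: 7 cis-fused lactol 6-(prop-1-yn-1-yl)tetrahydro-1H,3H-furo[3,4-c]furan-1,3a(4H)-diol, via hydroxy aldehyde 6 (not isolated)
Conditions: (S)-2-[diphenyl(trimethylsilyloxy)methyl]pyrrolidine (20 mol %), PhCO2H (20 mol %), CHCl3, rt
Reagents that add atoms: none
Why: The amine condenses with 4 to an (E)-s-trans iminium ion, a hydroxyl of 5 adds reversibly to its β-carbon (oxa-Michael, forming the O–C2 bond), and the enamine so formed attacks the ketone of the tethered dihydroxyacetone (aldol, forming the C1–C15 bond); hydrolysis releases 6, whose free CH2OH traps the aldehyde as lactol 7. This is the known amine-catalysed domino oxa-Michael/aldol/hemiacetalisation of enals with dihydroxyacetone, applied here to a β-alkynyl enal. The tetrahydrofuran ring closes in the aldol step by 5-exo-trig (enolexo) attack on the carbonyl, and the temporary second ring by 5-exo-trig hemiacetalisation. C2 is set by the catalyst, whose diphenyl(silyloxy)methyl group shields one face of the iminium ion so that oxygen adds from the open face, which for the (S)-catalyst should correspond to the C2 configuration of the target; C1 and C15 follow from C2 and the cis-fusion and are erased in step 13. The step needs 1,4- over 1,6-addition on the enynyl iminium ion, secured because only the 1,4-adduct can close the five-membered ring irreversibly. The C3–C4 unit is carried as a triple bond because it has no alkene geometry that amine catalysis could scramble through a trienamine.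

**Step 3**
Reactants: 7 lactol
Product: 8 anomeric tert-butyldimethylsilyl ether of 7
Conditions: TBSCl, imidazole, CH2Cl2, 0 °C
Reagents that add atoms: tert-butyl(chloro)dimethylsilane, CC(C)(C)[Si](C)(C)Cl
Why: Silyl protection of the hemiacetal hydroxyl, which reacts far faster than the tertiary alcohol; this masks the aldehyde for the two hydrozirconations.

**Step 4**
Reactants: 8 silyl lactol
Product: 10 (E)-iodoalkene 1-O-TBS-6-[(1E)-2-iodoprop-1-en-1-yl]tetrahydro-1H,3H-furo[3,4-c]furan-1,3a(4H)-diol, via alkenylzirconocene chloride 9 (not isolated)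
Conditions: Cp2Zr(H)Cl (3 equiv), THF, rt to 40 °C; then I2, THF, 0 °C
Reagents that add atoms: iodine, II
Why: Hydrozirconation adds Zr–H syn across the alkyne with zirconium on the methyl-bearing carbon, away from the branched oxygenated C2, and iodinolysis with retention gives the (E)-iodoalkene; one equivalent of reagent is consumed by the tertiary hydroxyl.

**Step 5**
Reactants: 11 hexa-1,5-diyne
Product: 13 hepta-1,5-diyne, via lithium acetylide 12 (not isolated)
Conditions: n-BuLi (0.9 equiv), THF, −78 °C; then MeI, −78 °C to rt; fractional distillation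
Reagents that add atoms: iodomethane, CI
Why: Acetylide alkylation of one terminus; the statistical by-products (dimethylated diyne and unreacted 11) are removed by distillation.

**Step 6**
Reactants: 13 hepta-1,5-diyne
Product: 15 (3E)-4-methylnona-1,3-dien-7-yne, via alkenyldimethylalane 14 (not isolated)
Conditions: Me3Al (2 equiv), Cp2ZrCl2 (25 mol %), CH2Cl2, 0 °C to rt; then vinyl bromide, Pd(PPh3)4 (5 mol %), ZnCl2, THF, rt
Reagents that add atoms: trimethylaluminium, C[Al](C)C; vinyl bromide, C=CBr
Why: Zirconium-catalysed syn-carboalumination (Negishi) of the terminal alkyne places methyl on the internal carbon and leaves the internal alkyne untouched, and palladium-catalysed coupling of the alkenylalane with vinyl bromide proceeds with retention to the (3E)-diene.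

**Step 7**
Reactants: 15 (3E)-4-methylnona-1,3-dien-7-yne; 10 (E)-iodoalkene
Product: 17 1-O-TBS-6-[(1E,5E)-2,6-dimethylundeca-1,5-dien-9-yn-1-yl]tetrahydro-1H,3H-furo[3,4-c]furan-1,3a(4H)-diol, via B-alkyl-9-BBN 16 (not isolated)
Conditions: 9-BBN (1.0 equiv), THF, 0 °C to rt; then 10, PdCl2(dppf) (10 mol %), AsPh3, Cs2CO3, DMF/THF/H2O, rt
Reagents that add atoms: none
Why: 9-BBN adds to the terminal CH2 of the diene faster than to the internal alkyne or the trisubstituted alkene, and the primary alkylborane couples with the alkenyl iodide with retention (B-alkyl Suzuki–Miyaura coupling), which fixes the (E)-C3=C4 bond.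

**Step 8**
Reactants: 17 dienyne
Product: 19 1-O-TBS-6-[(1E,5E,9E)-10-iodo-2,6-dimethylundeca-1,5,9-trien-1-yl]tetrahydro-1H,3H-furo[3,4-c]furan-1,3a(4H)-diol, via alkenylzirconocene chloride 18 (not isolated)
Conditions: Cp2Zr(H)Cl (3 equiv), THF, 50 °C; then I2, THF, 0 °C
Reagents that add atoms: iodine, II
Why: Hydrozirconation of the 2-alkyne under equilibrating conditions should favour zirconium at the methyl terminus and iodinolysis gives the (E)-2-iodoalkene; the trisubstituted alkenes do not react and a minor regioisomer is removed by chromatography.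

**Step 9**
Reactants: 19 triene iodide
Product: 20 (7R,8R)-epoxide of 19
Conditions: D-fructose-derived Shi ketone (30 mol %), KHSO5 (Oxone), K2CO3, Bu4NHSO4, MeCN/dimethoxymethane/aq. Na2B4O7 buffer, 0 °C
Reagents that add atoms: potassium peroxymonosulfate (KHSO5, as Oxone), [K+].[O-]S(=O)(=O)OO
Why: Shi epoxidation, in which the chiral dioxirane attacks the only electron-rich trisubstituted alkene (C3=C4 is deactivated by the allylic ring oxygen and hindered by the ring, C11=C12 by iodine); the D-fructose-derived ketone should give the (7R,8R)-epoxide by the spiro transition-state model, independently of the remote C2.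

**Step 10**
Reactants: 20 epoxy silyl lactol
Product: 21 epoxy lactol
Conditions: TBAF, AcOH (1:1), THF, 0 °C
Reagents that add atoms: none
Why: Fluoride cleaves the anomeric silyl ether (desilylation), and the acetic acid buffer avoids base-induced retro-aldol opening of the lactol.

**Step 11**
Reactants: 21 epoxy lactol
Product: 22 vinyl diol 4-ethenyl-3-(hydroxymethyl)-5-[side chain]oxolan-3-ol
Conditions: Ph3PCH3Br, KHMDS (3.5 equiv each), THF, 0 °C; then 21, 0 °C to rt
Reagents that add atoms: methyltriphenylphosphonium bromide, C[P+](c1ccccc1)(c1ccccc1)c1ccccc1.[Br-]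
Why: Wittig methylenation of the lactol through its open hydroxy-aldehyde form, as is routine for furanose lactols; olefination should outpace enolisation of the α-branched aldehyde, and this opens the temporary ring and adds C13.

**Step 12**
Reactants: 22 vinyl diol
Product: 23 primary monoacetate of 22
Conditions: Ac2O, pyridine, CH2Cl2, 0 °C to rt
Reagents that add atoms: acetic anhydride, CC(=O)OC(C)=O
Why: Acetylation of the primary hydroxyl only, since the tertiary alcohol does not react under these conditions; this installs the C17 acetate of the target.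

**Step 13**
Reactants: 23 monoacetate
Product: 24 [(5R)-4-ethenyl-5-[side chain]-2,5-dihydrofuran-3-yl]methyl acetate
Conditions: methyl N-(triethylammoniosulfonyl)carbamate (Burgess reagent), THF, rt to 45 °C
Reagents that add atoms: none
Why: Burgess dehydration, in which the tertiary sulfamate undergoes syn-elimination with the cis, allylic H-1 to give the conjugated C1=C15/C13=C14 diene; the temperature is kept low so that the epoxide does not react with the reagent.

**Step 14**
Reactants: 24 diene acetate
Product: 26 lobophynin B, via B-alkyl-9-BBN 25 (not isolated)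
Conditions: 9-BBN (1.5 equiv), THF, 0 °C to rt; then slow addition to PdCl2(dppf) (20 mol %), AsPh3, Cs2CO3, DMF/THF/H2O, rt, 0.002 M
Reagents that add atoms: none
Why: 9-BBN hydroborates the terminal vinyl group of the diene at C13, and intramolecular B-alkyl Suzuki–Miyaura coupling with the (E)-alkenyl iodide under high dilution closes the 14-membered ring with retention of the C11=C12 geometry.

**Compound list**

In 19–25 "side chain" is the C3–C12 chain on C2 of the target: (1E)-4-[(2R,3R)-3-[(3E)-4-iodopent-3-en-1-yl]-3-methyloxiran-2-yl]-2-methylbut-1-en-1-yl (in 19 the non-epoxidised triene).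

1 | but-2-yn-1-ol | CC#CCO | starting material
2 | (triphenyl-λ5-phosphanylidene)acetaldehyde | O=CC=P(c1ccccc1)(c1ccccc1)c1ccccc1 | starting material
3 | but-2-ynal | CC#CC=O | intermediate
4 | (2E)-hex-2-en-4-ynal | CC#C/C=C/C=O | intermediate
5 | 1,3-dihydroxyacetone (used as its dimer) | OCC(=O)CO | starting material
6 | 4-hydroxy-4-(hydroxymethyl)-2-(prop-1-yn-1-yl)oxolane-3-carbaldehyde (C2 as in the target; CHO trans to propynyl, cis to CH2OH) | CC#C[C@H]1OC[C@](O)(CO)[C@@H]1C=O | intermediate
7 | 6-(prop-1-yn-1-yl)tetrahydro-1H,3H-furo[3,4-c]furan-1,3a(4H)-diol (cis-fused lactol, anomers) | CC#C[C@H]1OC[C@]2(O)COC(O)[C@H]12 | intermediate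
8 | 1-O-tert-butyldimethylsilyl ether of 7 | CC#C[C@H]1OC[C@]2(O)COC(O[Si](C)(C)C(C)(C)C)[C@H]12 | intermediate
9 | alkenylzirconocene chloride from 8 (Zr on the methyl-bearing carbon, drawn with free 3a-OH) | Cl[Zr](C1C=CC=C1)(C1C=CC=C1)/C(C)=C/[C@H]1OC[C@]2(O)COC(O[Si](C)(C)C(C)(C)C)[C@H]12 | intermediate
10 | 1-O-TBS-6-[(1E)-2-iodoprop-1-en-1-yl]tetrahydro-1H,3H-furo[3,4-c]furan-1,3a(4H)-diol | I/C(C)=C/[C@H]1OC[C@]2(O)COC(O[Si](C)(C)C(C)(C)C)[C@H]12 | intermediate
11 | hexa-1,5-diyne | C#CCCC#C | starting material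
12 | lithium hexa-1,5-diyn-1-ide | [Li]C#CCCC#C | intermediate
13 | hepta-1,5-diyne | CC#CCCC#C | intermediate
14 | dimethyl[(1E)-2-methylhept-1-en-5-yn-1-yl]alane | C[Al](C)/C=C(\C)CCC#CC | intermediate
15 | (3E)-4-methylnona-1,3-dien-7-yne | C=C/C=C(\C)CCC#CC | intermediate
16 | 9-[(3E)-4-methylnon-3-en-7-yn-1-yl]-9-borabicyclo[3.3.1]nonane | CC#CCC/C(C)=C/CCB1C2CCCC1CCC2 | intermediate
17 | 1-O-TBS-6-[(1E,5E)-2,6-dimethylundeca-1,5-dien-9-yn-1-yl]tetrahydro-1H,3H-furo[3,4-c]furan-1,3a(4H)-diol | CC#CCC/C(C)=C/CC/C(C)=C/[C@H]1OC[C@]2(O)COC(O[Si](C)(C)C(C)(C)C)[C@H]12 | intermediate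
18 | alkenylzirconocene chloride from 17 (Zr on C12, drawn with free 3a-OH) | Cl[Zr](C1C=CC=C1)(C1C=CC=C1)/C(C)=C/CC/C(C)=C/CC/C(C)=C/[C@H]1OC[C@]2(O)COC(O[Si](C)(C)C(C)(C)C)[C@H]12 | intermediate
19 | 1-O-TBS-6-[(1E,5E,9E)-10-iodo-2,6-dimethylundeca-1,5,9-trien-1-yl]tetrahydro-1H,3H-furo[3,4-c]furan-1,3a(4H)-diol | I/C(C)=C/CC/C(C)=C/CC/C(C)=C/[C@H]1OC[C@]2(O)COC(O[Si](C)(C)C(C)(C)C)[C@H]12 | intermediate
20 | 1-O-TBS-6-[side chain]tetrahydro-1H,3H-furo[3,4-c]furan-1,3a(4H)-diol, (7R,8R)-epoxide | I/C(C)=C/CC[C@@]3(C)O[C@@H]3CC/C(C)=C/[C@H]1OC[C@]2(O)COC(O[Si](C)(C)C(C)(C)C)[C@H]12 | intermediate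
21 | 6-[side chain]tetrahydro-1H,3H-furo[3,4-c]furan-1,3a(4H)-diol (lactol, anomers) | I/C(C)=C/CC[C@@]3(C)O[C@@H]3CC/C(C)=C/[C@H]1OC[C@]2(O)COC(O)[C@H]12 | intermediate
22 | 4-ethenyl-3-(hydroxymethyl)-5-[side chain]oxolan-3-ol (H-4 cis to 3-OH) | I/C(C)=C/CC[C@@]3(C)O[C@@H]3CC/C(C)=C/[C@H]1OC[C@](O)(CO)[C@@H]1C=C | intermediate
23 | [4-ethenyl-3-hydroxy-5-[side chain]oxolan-3-yl]methyl acetate | I/C(C)=C/CC[C@@]3(C)O[C@@H]3CC/C(C)=C/[C@H]1OC[C@](O)(COC(C)=O)[C@@H]1C=C | intermediate
24 | [(5R)-4-ethenyl-5-[side chain]-2,5-dihydrofuran-3-yl]methyl acetate | I/C(C)=C/CC[C@@]3(C)O[C@@H]3CC/C(C)=C/[C@H]1OCC(COC(C)=O)=C1C=C | intermediate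
25 | B-alkyl-9-BBN from 24 (boron on C13) | I/C(C)=C/CC[C@@]3(C)O[C@@H]3CC/C(C)=C/[C@H]1OCC(COC(C)=O)=C1CCB1C2CCCC1CCC2 | intermediate
26 | lobophynin B | CC(=O)OCC1=C2CC/C(C)=C/CC[C@@]3(C)O[C@@H]3CC/C(C)=C/[C@H]2OC1 | target

**Step count and risks**

Total: 14 steps. Longest linear sequence: 12 steps (steps 1–4 and 7–14); steps 5–6 make the second fragment.

Step 2 (key step). The small enynyl iminium ion of 4 may undergo 1,6-addition or oligomerisation faster than the annulation, or the slim alkynyl group may give poor face discrimination. The fallback installs the alkyne after the ring. It sets out from 5, which is put through the same domino reaction with (2E)-4-(benzyloxy)but-2-enal F1, a plain γ-alkoxy enal, to give the benzyloxymethyl lactol F2. Silylation as in step 3 gives the silyl lactol F3, hydrogenolysis (H2, Pd/C, EtOAc) the primary alcohol F4, and Dess–Martin oxidation the aldehyde F5. The Ohira–Bestmann reagent (K2CO3, MeOH) then gives the terminal alkyne F6, and C-methylation (n-BuLi, 2 equiv, THF, −78 °C; then MeI) returns to 8.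

Step 14. Zerovalent palladium may ionise the allylic acetate, or the aqueous base may cleave it, during the slow ring closure. The fallback introduces the acetate last. From 22, TBSCl/imidazole gives the primary silyl ether F7 and Burgess dehydration the diene silyl ether F8. 9-BBN gives the borane F9, and the same Suzuki–Miyaura macrocyclisation gives the macrocyclic silyl ether F10. TBAF gives the macrocyclic alcohol F11, and Ac2O/pyridine returns to 26.

Step 13. The sulfamate of 23 may eliminate toward C16 or C17 (enol ether or enol acetate) instead of toward C1, or the reagent may attack the epoxide. The fallback forms the ring alkene by E1cB elimination at the lactone level, where only H-1 is acidic. From 21, TEMPO/PhI(OAc)2 (CH2Cl2) gives the β-hydroxy lactone F12 and MsCl/Et3N/DMAP the fused butenolide F13. DIBAL-H (CH2Cl2, −78 °C) gives the unsaturated lactol F14 and Ph3P=CH2 the dienol F15; acetylation as in step 12 returns to 24.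

**Further compounds**

F1 | step 2 | (2E)-4-(benzyloxy)but-2-enal | O=C/C=C/COCc1ccccc1
F2 | step 2 | 6-[(benzyloxy)methyl]tetrahydro-1H,3H-furo[3,4-c]furan-1,3a(4H)-diol | C(OCc1ccccc1)[C@H]1OC[C@]2(O)COC(O)[C@H]12
F3 | step 2 | 1-O-TBS ether of F2 | C(OCc1ccccc1)[C@H]1OC[C@]2(O)COC(O[Si](C)(C)C(C)(C)C)[C@H]12
F4 | step 2 | 1-O-TBS-6-(hydroxymethyl)tetrahydro-1H,3H-furo[3,4-c]furan-1,3a(4H)-diol | OC[C@H]1OC[C@]2(O)COC(O[Si](C)(C)C(C)(C)C)[C@H]12
F5 | step 2 | 6-carbaldehyde from F4 | O=C[C@H]1OC[C@]2(O)COC(O[Si](C)(C)C(C)(C)C)[C@H]12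
F6 | step 2 | 1-O-TBS-6-ethynyltetrahydro-1H,3H-furo[3,4-c]furan-1,3a(4H)-diol | C#C[C@H]1OC[C@]2(O)COC(O[Si](C)(C)C(C)(C)C)[C@H]12
F7 | step 14 | primary tert-butyldimethylsilyl ether of 22 | I/C(C)=C/CC[C@@]3(C)O[C@@H]3CC/C(C)=C/[C@H]1OC[C@](O)(CO[Si](C)(C)C(C)(C)C)[C@@H]1C=C
F8 | step 14 | silyl ether analogue of 24 | I/C(C)=C/CC[C@@]3(C)O[C@@H]3CC/C(C)=C/[C@H]1OCC(CO[Si](C)(C)C(C)(C)C)=C1C=C
F9 | step 14 | B-alkyl-9-BBN from F8 | I/C(C)=C/CC[C@@]3(C)O[C@@H]3CC/C(C)=C/[C@H]1OCC(CO[Si](C)(C)C(C)(C)C)=C1CCB1C2CCCC1CCC2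
F10 | step 14 | macrocyclic 17-O-TBS ether (silyl analogue of 26) | CC(C)(C)[Si](C)(C)OCC1=C2CC/C(C)=C/CC[C@@]3(C)O[C@@H]3CC/C(C)=C/[C@H]2OC1
F11 | step 14 | macrocyclic 17-alcohol (deacetyl 26) | OCC1=C2CC/C(C)=C/CC[C@@]3(C)O[C@@H]3CC/C(C)=C/[C@H]2OC1
F12 | step 13 | β-hydroxy lactone from 21 | I/C(C)=C/CC[C@@]3(C)O[C@@H]3CC/C(C)=C/[C@H]1OC[C@]2(O)COC(=O)[C@H]12
F13 | step 13 | fused butenolide 6-[side chain]-4,6-dihydro-1H,3H-furo[3,4-c]furan-1-one | I/C(C)=C/CC[C@@]3(C)O[C@@H]3CC/C(C)=C/[C@H]1OCC2=C1C(=O)OC2
F14 | step 13 | unsaturated lactol from F13 | I/C(C)=C/CC[C@@]3(C)O[C@@H]3CC/C(C)=C/[C@H]1OCC2=C1C(O)OC2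
F15 | step 13 | dienol [(5R)-4-ethenyl-5-[side chain]-2,5-dihydrofuran-3-yl]methanol | I/C(C)=C/CC[C@@]3(C)O[C@@H]3CC/C(C)=C/[C@H]1OCC(CO)=C1C=C
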